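**Retrosynthetic overview**
1. Feature: ring A carries oxygen on the four adjacent carbons C5, C6, C7 and C8, with O5 and O8 para. These are the four carbons of a squarate in hydroquinone form, and C4a=C8a is the free C5=C6 double bond of a preformed ring C (a 4-pyranone).
2. Endgame: O7–H comes from a tert-butyl ether (acid). O8–CH3 comes from the free 8-OH of a 5,8-hydroquinone whose 5-OH is tied up by its hydrogen bond to C4=O.
3. Key disconnection C8–C8a: ring A arises from a 4-hydroxy-4-(4-oxopyran-3-yl)cyclobutenone by 4π opening to a dienylketene and 6π closure.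
4. Bond C5–C4a: a C5-magnesiated 2-aryl-3-methoxy-4-pyranone adds 1,2 to tert-butyl methyl squarate at the carbonyl beside the C–OMe carbon.
5. Ring order: ring C is bought (pyromeconic acid), ring B is attached at C2 by Suzuki coupling, and ring A is formed last.

Key step: step 7

Remark: the target SMILES holds no stereocentre, axis or stereogenic double bond, so the target is achiral and no enantioselective step is needed. The only lasting stereocentre on the way (the carbinol carbon of the cyclobutenone precursor) is made racemic and is erased in the key step.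

**Step 1**
Reactants: 1 pyromeconic acid (3-hydroxy-4H-pyran-4-one)
Product: 2 3-hydroxy-2-iodo-4H-pyran-4-one
Conditions: NIS (1.05 equiv), MeCN, 0 °C to rt, dark
Reagents that add atoms: N-iodosuccinimide, O=C1CCC(=O)N1I
Why: Electrophilic iodination of the enolic 3-hydroxy-4-pyranone should go to C2, the β-carbon of the enol ortho to the hydroxyl, which is where pyromeconic and kojic acid take up halogens and carbon electrophiles.

**Step 2**
Reactants: 2 3-hydroxy-2-iodo-4H-pyran-4-one
Product: 3 2-iodo-3-methoxy-4H-pyran-4-one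
Conditions: MeI, K2CO3, acetone, 40 °C
Reagents that add atoms: iodomethane, CI
Why: Williamson O-methylation of the acidic enol needs only carbonate, which in acetone is too weakly nucleophilic to displace the C2 iodide or open the pyranone.

**Step 3**
Reactants: 3 2-iodo-3-methoxy-4H-pyran-4-one; 4 4-methoxyphenylboronic acid
Product: 5 3-methoxy-2-(4-methoxyphenyl)-4H-pyran-4-one
Conditions: Pd(PPh3)4 (3 mol %), K2CO3, dioxane/H2O, 80 °C
Reagents that add atoms: none
Why: In this Suzuki–Miyaura coupling the C2–I bond is a vinylogous acyl iodide that undergoes oxidative addition readily, and halopyranones and halochromones with a free CH next to the ring oxygen tolerate aqueous carbonate in such couplings.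

**Step 4**
Reactants: 5 3-methoxy-2-(4-methoxyphenyl)-4H-pyran-4-one
Product: 6 5-iodo-3-methoxy-2-(4-methoxyphenyl)-4H-pyran-4-one
Conditions: NIS (1.1 equiv), TFA (0.3 equiv), MeCN, rt to 50 °C
Reagents that add atoms: N-iodosuccinimide, O=C1CCC(=O)N1I
Why: Electrophilic α-iodination of a 4-pyranone should take C5, the nucleophilic β-carbon of the O1–C6=C5 enol ether and the counterpart of C3 in chromone and flavone halogenation, ahead of the anisyl ring, which is deactivated as the donor end of a vinylogous 4-methoxybenzoyl system.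

**Step 5**
Reactants: 7 dimethyl squarate (3,4-dimethoxycyclobut-3-ene-1,2-dione)
Product: 8 tert-butyl methyl squarate (3-tert-butoxy-4-methoxycyclobut-3-ene-1,2-dione)
Conditions: t-BuOLi (1.0 equiv), THF, −78 to −20 °C; aq NH4Cl
Reagents that add atoms: lithium tert-butoxide, CC(C)(C)[O-].[Li+]
Why: In this vinylogous transesterification by addition–elimination, tert-butoxide adds to an alkoxy-bearing ring carbon and the less basic methoxide leaves as sparingly soluble lithium methoxide (as when metal tert-butoxides turn methyl esters into tert-butyl esters), while the bulk of the first tert-butoxy group slows a second exchange.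

**Step 6**
Reactants: 6 5-iodo-3-methoxy-2-(4-methoxyphenyl)-4H-pyran-4-one; 8 tert-butyl methyl squarate
Product: 10 (±)-2-tert-butoxy-4-hydroxy-3-methoxy-4-[5-methoxy-6-(4-methoxyphenyl)-4-oxo-4H-pyran-3-yl]cyclobut-2-enone, via pyranonylmagnesium chloride 9 (not isolated)
Conditions: i-PrMgCl·LiCl (1.05 equiv), THF, −40 °C; then cannulated into 8 (1.2 equiv), THF, −78 to −40 °C; aq NH4Cl at low temperature; Et3N-washed silica
Reagents that add atoms: isopropylmagnesium chloride, CC(C)[Mg]Cl (its MgCl is carried by intermediate 9 only; nothing of it stays in 10)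
Why: Iodine–magnesium exchange of an electron-poor α-iodo-β-alkoxyenone (as with 5-iodo-1,3-dioxin-4-ones and iodouracils) gives a Grignard reagent that is kept cold to suppress β-elimination of the ring oxygen, its 1,2-addition to the squarate should take the carbonyl beside the C–OMe carbon because the tert-butoxy group screens the other one, and the new carbinol stereocentre forms as a racemate, which does not matter because step 7 erases it.

**Step 7**
Reactants: 10 (±)-2-tert-butoxy-4-hydroxy-3-methoxy-4-[5-methoxy-6-(4-methoxyphenyl)-4-oxo-4H-pyran-3-yl]cyclobut-2-enone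
Product: 13 7-tert-butoxy-5,8-dihydroxy-3,6,4'-trimethoxyflavone, via dienylketene 11 (not isolated), via bicyclic dienone 12 (not isolated)
Conditions: degassed PhMe (0.02 M), 110 °C, Ar
Reagents that add atoms: none
Why: Heating cleaves the bond between the ring carbonyl and the carbinol carbon in a conrotatory 4π electrocyclic opening, and the donor hydroxyl turns outward (torquoselectivity), so the pyranonyl group lies cis to the ketene arm in 11. Ring A then closes by a thermal disrotatory 6π electrocyclisation in which the ketene carbon (future C8) bonds to the pyranone CH next to the ring oxygen (future C8a), and dienone 12 enolises irreversibly to the aromatic 5,8-hydroquinone 13. The closest known reaction type is the Moore ring expansion of 4-alkenyl- and 4-heteroaryl-4-hydroxycyclobutenones to hydroquinones, which also tolerates tert-butoxy substituents. No stereocentre remains, because the racemic carbinol carbon becomes sp2 C5 and the transient C8a–H centre of 12 is lost on tautomerisation. The step needs a single direction of closure, and the substrate gives it: the other flank of the pyranonyl carbon is the C4 carbonyl, whose hydrogen bond to the enol OH of 11 also holds the CH flank toward the ketene. The order carbinol carbon to C5, C–OMe to C6, C–Ot-Bu to C7 and C=O to C8 carries over unchanged, and neutral, oxygen-free toluene spares both the tert-butyl ether and the hydroquinone.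

**Step 8**
Reactants: 13 7-tert-butoxy-5,8-dihydroxy-3,6,4'-trimethoxyflavone
Product: 14 7-tert-butoxy-5-hydroxy-3,6,8,4'-tetramethoxyflavone
Conditions: MeI (1.1 equiv), K2CO3 (1.2 equiv), degassed DMF, rt, Ar
Reagents that add atoms: iodomethane, CI
Why: Williamson methylation with a weak base should touch only the free 8-OH, because the 5-OH sits in a six-membered hydrogen bond to the C4 carbonyl (the usual selectivity of 5-hydroxyflavones), and exclusion of air prevents base-promoted oxidation to the 5,8-quinone.

**Step 9**
Reactants: 14 7-tert-butoxy-5-hydroxy-3,6,8,4'-tetramethoxyflavone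
Product: 15 5,7-dihydroxy-3,6,8,4'-tetramethoxyflavone
Conditions: TFA/CH2Cl2 (1:4), 0 °C to rt
Reagents that add atoms: none
Why: Acidolysis of the aryl tert-butyl ether through the tert-butyl cation (E1 loss of isobutene) leaves the aryl methyl ethers and the flavone core intact, and the fully substituted ring A offers no site for Friedel–Crafts re-alkylation.

**Compound list**
1 | pyromeconic acid (3-hydroxy-4H-pyran-4-one) | O=c1ccocc1O | starting material
2 | 3-hydroxy-2-iodo-4H-pyran-4-one | O=c1ccoc(I)c1O | intermediate
3 | 2-iodo-3-methoxy-4H-pyran-4-one | COc1c(I)occc1=O | intermediate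
4 | 4-methoxyphenylboronic acid | COc1ccc(B(O)O)cc1 | starting material
5 | 3-methoxy-2-(4-methoxyphenyl)-4H-pyran-4-one | COc1ccc(-c2occc(=O)c2OC)cc1 | intermediate
6 | 5-iodo-3-methoxy-2-(4-methoxyphenyl)-4H-pyran-4-one | COc1ccc(-c2occ(I)c(=O)c2OC)cc1 | intermediate
7 | dimethyl squarate | COC1=C(OC)C(=O)C1=O | starting material
8 | tert-butyl methyl squarate (3-tert-butoxy-4-methoxycyclobut-3-ene-1,2-dione) | COC1=C(OC(C)(C)C)C(=O)C1=O | intermediate
9 | [5-methoxy-6-(4-methoxyphenyl)-4-oxo-4H-pyran-3-yl]magnesium chloride (not isolated) | COc1ccc(-c2occ([Mg]Cl)c(=O)c2OC)cc1 | intermediate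
10 | 2-tert-butoxy-4-hydroxy-3-methoxy-4-[5-methoxy-6-(4-methoxyphenyl)-4-oxo-4H-pyran-3-yl]cyclobut-2-enone (racemic, one enantiomer drawn) | O=C1C(OC(C)(C)C)=C(OC)[C@]1(O)c1coc(-c2ccc(OC)cc2)c(OC)c1=O | intermediate
11 | (Z)-dienylketene, hydroxyl trans and pyranonyl cis to the ketene arm (not isolated) | O=C=C(OC(C)(C)C)/C(OC)=C(/O)c1coc(-c2ccc(OC)cc2)c(OC)c1=O | intermediate
12 | 8a-H bicyclic dienone, keto tautomer of 13 (racemic, one enantiomer drawn, not isolated) | COc1ccc(cc1)C1=C(OC)C(=O)C2=C(O)C(OC)=C(OC(C)(C)C)C(=O)[C@H]2O1 | intermediate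
13 | 7-tert-butoxy-5,8-dihydroxy-3,6,4'-trimethoxyflavone | COc1ccc(-c2oc3c(O)c(OC(C)(C)C)c(OC)c(O)c3c(=O)c2OC)cc1 | intermediate
14 | 7-tert-butoxy-5-hydroxy-3,6,8,4'-tetramethoxyflavone | COc1ccc(-c2oc3c(OC)c(OC(C)(C)C)c(OC)c(O)c3c(=O)c2OC)cc1 | intermediate
15 | 5,7-dihydroxy-3,6,8,4'-tetramethoxyflavone (achiral) | COc1ccc(-c2oc3c(OC)c(O)c(OC)c(O)c3c(=O)c2OC)cc1 | target

**Total step count:** 9
**Longest linear sequence:** 8 steps (steps 1–4 and 6–9). Step 5 is a one-step side branch.

**Steps most likely to fail**

1. **Step 7.** Some inward rotation of the hydroxyl could let it lactonise onto the ketene, and the very electron-rich hydroquinone could oxidise in air during isolation.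
   Fallback (sets out from 10, comes back at 14): the ring expansion is run on a monoprotected substrate.
   - Carbinol 10 is silylated (TESOTf, 2,6-lutidine, CH2Cl2, −78 °C) to 2-tert-butoxy-3-methoxy-4-[5-methoxy-6-(4-methoxyphenyl)-4-oxo-4H-pyran-3-yl]-4-(triethylsilyloxy)cyclobut-2-enone F1.
   - A siloxy group also rotates outward and cannot add to the ketene, so thermolysis in degassed toluene should give 7-tert-butoxy-8-hydroxy-3,6,4'-trimethoxy-5-(triethylsilyloxy)flavone F2. This compound cannot become a quinone and has a single free phenol.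
   - MeI/K2CO3 should give 7-tert-butoxy-3,6,8,4'-tetramethoxy-5-(triethylsilyloxy)flavone F3, and TBAF/AcOH removes the silyl group to reach 14.

2. **Step 6.** Site selectivity between the two unlike squarate carbonyls may erode, and the magnesiated pyranone may partly fragment before it adds.
   Fallback (sets out from 9, comes back at 15): the choice between carbonyls is removed, and O6 and O7 are told apart later by phenol acidity.
   - Reagent 9 is added to symmetrical, commercial diisopropyl squarate (CC(C)OC1=C(OC(C)C)C(=O)C1=O) to give 4-hydroxy-2,3-diisopropoxy-4-[5-methoxy-6-(4-methoxyphenyl)-4-oxo-4H-pyran-3-yl]cyclobut-2-enone F4.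
   - The same thermolysis should give 5,8-dihydroxy-6,7-diisopropoxy-3,4'-dimethoxyflavone F5, and MeI/K2CO3 under argon should give 5-hydroxy-6,7-diisopropoxy-3,8,4'-trimethoxyflavone F6.
   - BCl3 (CH2Cl2, −78 to 0 °C) cleaves secondary alkyl aryl ethers ahead of methyl ethers and should give 5,6,7-trihydroxy-3,8,4'-trimethoxyflavone F7.
   - The 7-OH, conjugated para to the C4 carbonyl and the most acidic, is benzylated first (BnBr 1 equiv, K2CO3, DMF, Ar) to 7-benzyloxy-5,6-dihydroxy-3,8,4'-trimethoxyflavone F8.
   - The 6-OH is methylated while the 5-OH stays chelated (MeI, K2CO3) to give 7-benzyloxy-5-hydroxy-3,6,8,4'-tetramethoxyflavone F9, and hydrogenolysis (H2, Pd/C, EtOAc) gives 15.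

3. **Step 4.** Iodination could drift to the anisyl position ortho to the methoxy group, or stall because the partly protonated pyranone is a poor nucleophile.
   Fallback (sets out from 3, comes back at 6): the C5 iodine is installed before any arene is present.
   - Compound 3 with NIS in TFA should give 2,5-diiodo-3-methoxy-4H-pyran-4-one F10.
   - A site-selective Suzuki–Miyaura coupling with 4 (1.0 equiv, Pd(PPh3)4, K2CO3, rt to 40 °C) should then take C2–I. This β-iodide of the enone, next to the ring oxygen, undergoes oxidative addition faster than the α-iodide at C5, just as the β-halide reacts first in 3,4-dihalobutenolides. The product is 6.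

**Further compounds**
F1 | step 7 | 2-tert-butoxy-3-methoxy-4-[5-methoxy-6-(4-methoxyphenyl)-4-oxo-4H-pyran-3-yl]-4-(triethylsilyloxy)cyclobut-2-enone (racemic, one enantiomer drawn) | O=C1C(OC(C)(C)C)=C(OC)[C@]1(O[Si](CC)(CC)CC)c1coc(-c2ccc(OC)cc2)c(OC)c1=O
F2 | step 7 | 7-tert-butoxy-8-hydroxy-3,6,4'-trimethoxy-5-(triethylsilyloxy)flavone | COc1ccc(-c2oc3c(O)c(OC(C)(C)C)c(OC)c(O[Si](CC)(CC)CC)c3c(=O)c2OC)cc1
F3 | step 7 | 7-tert-butoxy-3,6,8,4'-tetramethoxy-5-(triethylsilyloxy)flavone | COc1ccc(-c2oc3c(OC)c(OC(C)(C)C)c(OC)c(O[Si](CC)(CC)CC)c3c(=O)c2OC)cc1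
F4 | step 6 | 4-hydroxy-2,3-diisopropoxy-4-[5-methoxy-6-(4-methoxyphenyl)-4-oxo-4H-pyran-3-yl]cyclobut-2-enone (racemic, one enantiomer drawn) | O=C1C(OC(C)C)=C(OC(C)C)[C@]1(O)c1coc(-c2ccc(OC)cc2)c(OC)c1=O
F5 | step 6 | 5,8-dihydroxy-6,7-diisopropoxy-3,4'-dimethoxyflavone | COc1ccc(-c2oc3c(O)c(OC(C)C)c(OC(C)C)c(O)c3c(=O)c2OC)cc1
F6 | step 6 | 5-hydroxy-6,7-diisopropoxy-3,8,4'-trimethoxyflavone | COc1ccc(-c2oc3c(OC)c(OC(C)C)c(OC(C)C)c(O)c3c(=O)c2OC)cc1
F7 | step 6 | 5,6,7-trihydroxy-3,8,4'-trimethoxyflavone | COc1ccc(-c2oc3c(OC)c(O)c(O)c(O)c3c(=O)c2OC)cc1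
F8 | step 6 | 7-benzyloxy-5,6-dihydroxy-3,8,4'-trimethoxyflavone | COc1ccc(-c2oc3c(OC)c(OCc4ccccc4)c(O)c(O)c3c(=O)c2OC)cc1
F9 | step 6 | 7-benzyloxy-5-hydroxy-3,6,8,4'-tetramethoxyflavone | COc1ccc(-c2oc3c(OC)c(OCc4ccccc4)c(OC)c(O)c3c(=O)c2OC)cc1
F10 | step 4 | 2,5-diiodo-3-methoxy-4H-pyran-4-one | O=c1c(I)coc(I)c1OC
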